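Slowness is what to look for here: a flask can show no substrate within the hour and still be making target. The capture agent's charge is what differs between these flasks, and the two earlier runs hold 0.21 mM of it in dusk and 23 mM in midnight.

| flask | substrate | capture agent | remark | time |
|---|---|---|---|---|
| dusk | 10 mM | 0.21 mM | run made earlier |  |
| midnight | 10 mM | 23 mM | run made earlier |  |
| red | 10 mM | 0.150 mM |  | 5.0 h |
| ochre | 10 mM | 0.500 mM |  | 5.0 h |
| teal | 10 mM | 1.50 mM |  | 5.0 h |
| grey | 10 mM | 5.00 mM |  | 5.0 h |
| amber | 10 mM | 15.0 mM |  | 5.0 h |

| run | time / h | target / % | substrate / % |
|---|---|---|---|
| dusk | 0.250 | 66.9 | 21.5 |
| dusk | 0.667 | 84.8 | 0 |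
| dusk | 1.50 | 86.4 | 0 |
| dusk | 4.00 | 89.7 | 0 |
| midnight | 0.833 | 86.5 | 0 |
| midnight | 2.00 | 85.0 | 2.0 |
| midnight | 2.50 | 86.3 | 2.3 |
| midnight | 4.00 | 87.4 | 0 |

(scatter of a reading: 1 percentage point)

- the earlier runs were read with a standard deviation of 1 percentage point
- a reading or a percentage of target counts all its forms, free or not
- "hardly changes" means that all values lie within two and a half points (for a concentration: within two and a half percent of the largest)

- amount of target at the end, in percent of the substrate charged for red, ochre, teal, grey, amber, in this order
- the shape of the row from first to last (rises, then falls / rises all the way / falls, then rises / hardly changes / falls all the way)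

You have two ways to compare the ends, both using readings taken once substrate reads near zero: dusk from 0.667 h, midnight from 0.833 h. The first way takes means, 87.0% for dusk and 86.3% for midnight, a gap of 0.70 percentage points. The second takes the last readings, a gap of 2.3 points. They part, and the mean is the one that cheats: the dusk readings rise at each step, from 84.8% through 86.4% to 89.7%, so their mean describes a middle time and not the end.

So measure the rise itself. Dusk climbs 4.9 points after its substrate reads 0%, more than the 0.9 points of midnight. The difference, 4 points, is the capturable climb: the late target a flask with little agent gains beyond what a flask with much agent gains. Built from 4 readings of scatter 1 point, it carries twice that scatter, so it is a rough reading.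

Now join the ends. Red holds less agent than dusk, so you carry dusk forward: its last stretch, extended from 4.00 h to 5.0 h, gives 91.0%. For amber, at 15.0 mM, you take the last midnight reading, 87.4%. Your row therefore spans 3.6 points, outside the band of 2.5 points that counts as hardly changing, and you expect a steady fall.

The forecast differs. It gives 86.5% for red and 86.5% for amber, with the shape hardly changes, having pooled the late points and found them “the same within the 1-point reading error”.

The flask gives 91.4%, 91.1%, 90.5%, 88.9% and 86.9% from red to amber, so the row falls all the way.

    substrate → target (k = 0.0910 /min)
    substrate → intermediate A (k = 0.00890 /min)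
    intermediate A → intermediate B (k = 0.00640 /min)
    intermediate B → target (k = 0.0280 /min)
    capture agent + intermediate A → trapped intermediate (k = 1.30 /M/min)
    2 substrate → self-condensation product (k = 0.750 /M/min)
    crystals ⇌ target, rate k7*(cs7 - [target]) while solid is left; crystals form when [target] > cs7 (solubility = 0.640 mM, k = 1.20 /min)

The fall from red to amber is 4.4 points, against a capturable climb of 4 points read from dusk and midnight. Part of the target in red comes through intermediate B, for without that step red ends at 84.9% instead of 91.4%, and the run without capture of intermediate A shows a red-to-amber change of 0 points instead of −4.4 points. Grey, at 5.00 mM, ends 2.5 points below red, about 62.5% of that reading, with 3.99% trapped intermediate.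

The readings are calculated on assumed constants; scatter was added.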